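**Retrosynthetic overview**
- The target is the bis-desilylated form of its silyl-protected ester. The pyran ring (ring B) is opened at the O2–C3 bond to the enol of a 4-formyl-3-alkynylcyclohexenone, which comes from 1,4-reduction of an enal.
- That enal is an ortho-quinol ester. It is disconnected at the C7–O bond to 2-alkynyl-4-hydroxy-5-methylbenzaldehyde and an orsellinate delivered from a chiral trivalent-iodine reagent. This step sets the only stereocentre.
- The phenol comes from Sonogashira coupling of 2-bromo-4-hydroxy-5-methylbenzaldehyde with (E)-pent-2-en-4-ynyl acetate.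
- Ring order: ring A (carbocycle) is bought as a benzene ring and dearomatized; ring B (pyran) is closed last; the orsellinate ring is bought.

Assumption: (E)-pent-2-en-4-yn-1-ol, orsellinic acid and the lactamide iodoarene are taken as catalogue items, and the route is written for the iodane enantiomer giving the (S) centre.

**Step 1**
Reactants: 1 4-bromo-2-methoxy-1-methylbenzene
Product: 2 2-bromo-4-methoxy-5-methylbenzaldehyde
Conditions: Cl2CHOMe, TiCl4, CH2Cl2, 0 °C; aqueous work-up
Reagents that add atoms: dichloromethyl methyl ether, ClC(Cl)OC; water, O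
Why: Rieche formylation (electrophilic aromatic substitution) goes para to the methoxy group, the most activated and least hindered position, which is ortho to bromine.

**Step 2**
Reactants: 2 2-bromo-4-methoxy-5-methylbenzaldehyde
Product: 3 2-bromo-4-hydroxy-5-methylbenzaldehyde
Conditions: BBr3, CH2Cl2, −78 °C to rt; H2O
Reagents that add atoms: none
Why: Lewis-acid aryl methyl ether cleavage with BBr3 frees the phenol and leaves the aldehyde and the aryl bromide untouched.

**Step 3**
Reactants: 4 (E)-pent-2-en-4-yn-1-ol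
Product: 5 (E)-pent-2-en-4-yn-1-yl acetate
Conditions: Ac2O, pyridine, DMAP (cat.), CH2Cl2, 0 °C to rt
Reagents that add atoms: acetic anhydride, CC(=O)OC(C)=O
Why: Standard O-acetylation of a primary allylic alcohol by nucleophilic catalysis; the alkene geometry is not touched.

**Step 4**
Reactants: 3 2-bromo-4-hydroxy-5-methylbenzaldehyde; 5 (E)-pent-2-en-4-yn-1-yl acetate
Product: 6 (E)-5-(2-formyl-5-hydroxy-4-methylphenyl)pent-2-en-4-yn-1-yl acetate
Conditions: PdCl2(PPh3)2 (3 mol %), CuI (5 mol %), Et3N, THF, 45 °C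
Reagents that add atoms: none
Why: Sonogashira coupling at the aryl bromide activated by the ortho formyl group; oxidative addition there should outrun ionization of the primary allylic acetate at this temperature.

**Step 5**
Reactants: 7 orsellinic acid (2,4-dihydroxy-6-methylbenzoic acid)
Product: 9 2,4-bis(tert-butyldimethylsilyloxy)-6-methylbenzoic acid, via tris-silyl orsellinate 8 (not isolated)
Conditions: TBSCl (3.5 equiv), imidazole, DMF, rt; then AcOH/THF/H2O, rt
Reagents that add atoms: tert-butyldimethylsilyl chloride, CC(C)(C)[Si](C)(C)Cl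
Why: Exhaustive silylation followed by selective hydrolysis of the far more labile silyl ester leaves both aryl silyl ethers in place.

**Step 6**
Reactants: 10 2-iodo-1,3-bis[1-(mesitylcarbamoyl)ethoxy]benzene; 9 2,4-bis(tert-butyldimethylsilyloxy)-6-methylbenzoic acid (2.05 equiv)
Product: 12 {2,6-bis[1-(mesitylcarbamoyl)ethoxy]phenyl}-λ3-iodanediyl bis[2,4-bis(tert-butyldimethylsilyloxy)-6-methylbenzoate], via diacetoxyiodoarene 11 (not isolated)
Conditions: AcOOH, AcOH, rt; then 9, PhCl, 45 °C, reduced pressure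
Reagents that add atoms: none
Why: Peracid oxidation of an aryl iodide to its diacetoxy-λ3-iodane, then carboxylate ligand exchange driven by removal of acetic acid, is the standard preparation of [bis(acyloxy)iodo]arenes.

**Step 7**
Reactants: 6 (E)-5-(2-formyl-5-hydroxy-4-methylphenyl)pent-2-en-4-yn-1-yl acetate; 12 chiral bis(aroyloxy)-λ3-iodane (1.1 equiv, as the single enantiomer that delivers 13)
Product: 13 (1S)-4-[(E)-5-acetoxypent-3-en-1-yn-1-yl]-3-formyl-1-methyl-6-oxocyclohexa-2,4-dien-1-yl 2,4-bis(tert-butyldimethylsilyloxy)-6-methylbenzoate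
Conditions: 12, 4 Å MS, CHCl3, −30 °C
Reagents that add atoms: none
Why: Proposed new method: a reagent-controlled enantioselective acyloxylative dearomatization in which the phenol displaces one aroyloxy ligand on trivalent iodine, the amide N–H···O hydrogen bonds fold the two lactamide arms into a helical pocket, and the remaining iodine-bound carboxylate is passed through a seven-membered ligand-coupling transition state to one face of the methyl-bearing ortho carbon (better cation-stabilizing than the ortho CH, while the para carbon is blocked and deactivated by the formyl group) with loss of the iodoarene, the electron-poor phenol suppressing a free phenoxenium ion so that the chiral iodine stays attached during C–O bond formation and the (S) quaternary centre is set; the closest known reaction types are the Wessely acyloxylation of ortho-alkylphenols and the intramolecular Kita-type spirolactonization promoted by the same lactamide aryl-λ3-iodanes.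

**Step 8**
Reactants: 13 ortho-quinol ester enal
Product: 15 (7S)-3-[(E)-3-acetoxyprop-1-en-1-yl]-7-methyl-6-oxo-7,8-dihydro-6H-isochromen-7-yl 2,4-bis(tert-butyldimethylsilyloxy)-6-methylbenzoate, via formyl enone 14 (not isolated)
Conditions: [(Ph3P)CuH]6 (0.3 equiv), H2O (5 equiv), degassed THF, −20 to 0 °C; then CuI (10 mol %), i-Pr2NEt, rt
Reagents that add atoms: none
Why: Copper hydride 1,4-reduction puts hydride on the unsubstituted β-carbon of the enal (also the δ-terminus of the dienone), and the resulting vinylogous β-keto aldehyde enol adds through oxygen to the δ-carbon of the ynenone in a 6-endo-dig cycloisomerization (the ring closure used for azaphilone cores); the quaternary centre is not involved.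

**Step 9**
Reactants: 15 silyl-protected ester
Product: 16 (7S)-3-[(E)-3-acetoxyprop-1-en-1-yl]-7-methyl-6-oxo-7,8-dihydro-6H-isochromen-7-yl 2,4-dihydroxy-6-methylbenzoate (target)
Conditions: Bu4NF, AcOH (1:1), THF, 0 °C
Reagents that add atoms: none
Why: Buffered fluoride desilylation cleaves aryl silyl ethers within minutes while the allylic acetate, the tertiary ester and the pyranylidene ketone are left intact.

**Compound list**
1 | 4-bromo-2-methoxy-1-methylbenzene | COc1cc(Br)ccc1C | starting material
2 | 2-bromo-4-methoxy-5-methylbenzaldehyde | COc1cc(Br)c(C=O)cc1C | intermediate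
3 | 2-bromo-4-hydroxy-5-methylbenzaldehyde | Oc1cc(Br)c(C=O)cc1C | intermediate
4 | (E)-pent-2-en-4-yn-1-ol | OC/C=C/C#C | starting material
5 | (E)-pent-2-en-4-yn-1-yl acetate | CC(=O)OC/C=C/C#C | intermediate
6 | (E)-5-(2-formyl-5-hydroxy-4-methylphenyl)pent-2-en-4-yn-1-yl acetate | CC(=O)OC/C=C/C#Cc1cc(O)c(C)cc1C=O | intermediate
7 | orsellinic acid | Cc1cc(O)cc(O)c1C(=O)O | starting material
8 | tert-butyldimethylsilyl 2,4-bis(tert-butyldimethylsilyloxy)-6-methylbenzoate | Cc1cc(O[Si](C)(C)C(C)(C)C)cc(O[Si](C)(C)C(C)(C)C)c1C(=O)O[Si](C)(C)C(C)(C)C | intermediate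
9 | 2,4-bis(tert-butyldimethylsilyloxy)-6-methylbenzoic acid | Cc1cc(O[Si](C)(C)C(C)(C)C)cc(O[Si](C)(C)C(C)(C)C)c1C(=O)O | intermediate
10 | 2-iodo-1,3-bis[1-(mesitylcarbamoyl)ethoxy]benzene (C2-symmetric, single enantiomer; 10–12 drawn without their configuration) | CC(Oc1cccc(OC(C)C(=O)Nc2c(C)cc(C)cc2C)c1I)C(=O)Nc1c(C)cc(C)cc1C | starting material
11 | {2,6-bis[1-(mesitylcarbamoyl)ethoxy]phenyl}-λ3-iodanediyl diacetate | CC(Oc1cccc(OC(C)C(=O)Nc2c(C)cc(C)cc2C)c1I(OC(C)=O)OC(C)=O)C(=O)Nc1c(C)cc(C)cc1C | intermediate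
12 | {2,6-bis[1-(mesitylcarbamoyl)ethoxy]phenyl}-λ3-iodanediyl bis[2,4-bis(tert-butyldimethylsilyloxy)-6-methylbenzoate] | CC(Oc1cccc(OC(C)C(=O)Nc2c(C)cc(C)cc2C)c1I(OC(=O)c1c(C)cc(O[Si](C)(C)C(C)(C)C)cc1O[Si](C)(C)C(C)(C)C)OC(=O)c1c(C)cc(O[Si](C)(C)C(C)(C)C)cc1O[Si](C)(C)C(C)(C)C)C(=O)Nc1c(C)cc(C)cc1C | intermediate
13 | (1S)-4-[(E)-5-acetoxypent-3-en-1-yn-1-yl]-3-formyl-1-methyl-6-oxocyclohexa-2,4-dien-1-yl 2,4-bis(tert-butyldimethylsilyloxy)-6-methylbenzoate | CC(=O)OC/C=C/C#CC1=CC(=O)[C@@](C)(OC(=O)c2c(C)cc(O[Si](C)(C)C(C)(C)C)cc2O[Si](C)(C)C(C)(C)C)C=C1C=O | intermediate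
14 | (1S)-4-[(E)-5-acetoxypent-3-en-1-yn-1-yl]-3-formyl-1-methyl-6-oxocyclohex-4-en-1-yl 2,4-bis(tert-butyldimethylsilyloxy)-6-methylbenzoate (formyl/hydroxymethylene tautomers, C3 not defined) | CC(=O)OC/C=C/C#CC1=CC(=O)[C@@](C)(OC(=O)c2c(C)cc(O[Si](C)(C)C(C)(C)C)cc2O[Si](C)(C)C(C)(C)C)CC1C=O | intermediate
15 | (7S)-3-[(E)-3-acetoxyprop-1-en-1-yl]-7-methyl-6-oxo-7,8-dihydro-6H-isochromen-7-yl 2,4-bis(tert-butyldimethylsilyloxy)-6-methylbenzoate | CC(=O)OC/C=C/C1=CC2=CC(=O)[C@@](C)(OC(=O)c3c(C)cc(O[Si](C)(C)C(C)(C)C)cc3O[Si](C)(C)C(C)(C)C)CC2=CO1 | intermediate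
16 | (7S)-3-[(E)-3-acetoxyprop-1-en-1-yl]-7-methyl-6-oxo-7,8-dihydro-6H-isochromen-7-yl 2,4-dihydroxy-6-methylbenzoate | CC(=O)OC/C=C/C1=CC2=CC(=O)[C@@](C)(OC(=O)c3c(C)cc(O)cc3O)CC2=CO1 | target

**Totals**
Total step count: 9. Longest linear sequence: 6 steps (steps 1, 2, 4, 7, 8, 9, from compound 1).

**Steps most likely to fail**

Step 7 (the proposed new step). The para-formyl phenol may react slowly, the unsubstituted ortho carbon may compete (giving a catechol monoester after tautomerization), the level and sense of induction are untested, and the quinol ester 13 may dimerize by Diels–Alder reaction if kept warm. The fallback sets out from 6 and 9: a Wessely acyloxylation with Pb(OAc)4 pre-equilibrated with excess 9 in CH2Cl2 at 0 °C gives the racemic quinol ester F1, which is resolved by preparative chiral supercritical-fluid chromatography. The (S) enantiomer is compound 13, where the route resumes.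

Step 8. Copper hydride could also attack the aldehyde carbonyl or the ynenone, and the enol may close sluggishly. The fallback sets out from 13 and reaches the same ring by a redox-isomerization instead of a conjugate reduction. NaBH(OAc)3 reduces only the aldehyde to give the dienone alcohol F2. Ph3PAuCl/AgOTf-catalysed 6-endo hydroalkoxylation of the alkyne then gives the 1H-isochromen-6(7H)-one F3, a cyclic allyl ether. Its RuHCl(CO)(PPh3)3-catalysed allyl ether to enol ether isomerization moves the C8a=C8 double bond to C1=C8a and returns the route at compound 15.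

Step 4. Zerovalent palladium may ionize the allylic acetate of 5 in competition with the coupling. The fallback sets out from 3 and 4: Sonogashira coupling with the free enynol gives 4-hydroxy-2-[(E)-5-hydroxypent-3-en-1-yn-1-yl]-5-methylbenzaldehyde F4. Its primary allylic alcohol is then acetylated chemoselectively with vinyl acetate and immobilized Candida antarctica lipase B, which leaves the phenol free, and the route resumes at compound 6.

**Further compounds**
F1 | step 7 | racemic 4-[(E)-5-acetoxypent-3-en-1-yn-1-yl]-3-formyl-1-methyl-6-oxocyclohexa-2,4-dien-1-yl 2,4-bis(tert-butyldimethylsilyloxy)-6-methylbenzoate | CC(=O)OC/C=C/C#CC1=CC(=O)C(C)(OC(=O)c2c(C)cc(O[Si](C)(C)C(C)(C)C)cc2O[Si](C)(C)C(C)(C)C)C=C1C=O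
F2 | step 8 | (1S)-4-[(E)-5-acetoxypent-3-en-1-yn-1-yl]-3-(hydroxymethyl)-1-methyl-6-oxocyclohexa-2,4-dien-1-yl 2,4-bis(tert-butyldimethylsilyloxy)-6-methylbenzoate | CC(=O)OC/C=C/C#CC1=CC(=O)[C@@](C)(OC(=O)c2c(C)cc(O[Si](C)(C)C(C)(C)C)cc2O[Si](C)(C)C(C)(C)C)C=C1CO
F3 | step 8 | (7S)-3-[(E)-3-acetoxyprop-1-en-1-yl]-7-methyl-6-oxo-6,7-dihydro-1H-isochromen-7-yl 2,4-bis(tert-butyldimethylsilyloxy)-6-methylbenzoate | CC(=O)OC/C=C/C1=CC2=CC(=O)[C@@](C)(OC(=O)c3c(C)cc(O[Si](C)(C)C(C)(C)C)cc3O[Si](C)(C)C(C)(C)C)C=C2CO1
F4 | step 4 | 4-hydroxy-2-[(E)-5-hydroxypent-3-en-1-yn-1-yl]-5-methylbenzaldehyde | OC/C=C/C#Cc1cc(O)c(C)cc1C=O
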